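## Structural features

The target is a 2-aryl-2,3-dihydro-1-benzofuran. Benzo ring A (C3a to C7a) is fused to a dihydrofuran ring (O1, C2, C3, C3a, C7a), and C2 carries ring B, a 4-hydroxy-3,5-dimethoxyphenyl group. Ring A has a methoxy group at C7, next to O1, and an (E)-acrylic acid chain at C5, para to O1; C3 carries the hydroxymethyl carbon C9. C2 (S) and C3 (R) are neighbouring stereocentres with the aryl and hydroxymethyl groups trans. Nothing else in the molecule is stereogenic, so the absolute sense must come from a catalyst or reagent. The fragile sites are the C2–O1 bond (a benzylic aryl ether para to a free phenol, able to ionise in acid or open to a quinone methide), the benzylic C3–H, the oxidisable phenol and the (E)-cinnamic acid alkene. The real difficulty is twofold: setting two contiguous centres in the absolute sense, and keeping two carboxyl-level carbons (C9 and the acrylic carbon) distinguishable so that only C9 is reduced. The key step uses the fact that C2 and C3, with ring B on C2, ring A on C3 and O1 ortho to C3a, are the two alkene carbons of an (E)-2-hydroxystilbene. Adding O1 to C2 and the one-carbon unit C9 to C3 across that alkene closes the dihydrofuran ring and fixes both centres in one event.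

## Logic of the disconnections

10 to 9: the O–C(CH3)3 bond of the ester and the O–CH2OCH3 bond on ring B are cut. Both are acid-labile, so one operation removes them. The gain is that the acid and the ring B phenol stay masked through every earlier step. The demand is an acid treatment short and cold enough to spare the C2–O1 bond and the free primary alcohol.

9 to 8: no skeletal bond is cut; C9 is taken back from the alcohol to the methyl ester level. The reason is that C9 enters as carbon monoxide and so arrives as an ester. The demand is a hydride that reduces the saturated methyl ester and leaves the conjugated ester alone. This is why the acrylate is a tert-butyl ester: a methyl acrylate would be too close in reactivity to the C9 ester.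

8 to 7: the O1–C2 and C3–C9 bonds are cut, which removes the dihydrofuran ring and both stereocentres and leaves a flat, achiral stilbene. The ring A phenol of 7 must be free, because it is the nucleophile. The ring B phenol must be masked, because a free para-hydroxystilbene would offer a quinone methide pathway under divalent palladium and benzoquinone. The forward step must choose one alkene face, add O1 and C9 anti, and carbonylate faster than β-hydride elimination.

7 to 6 + 3: the bond between C3a of ring A and the alkene carbon C3 is cut. This divides the molecule into two fragments of similar size, each one or two steps from a commercial aldehyde. It also shortens the longest linear sequence compared with olefinating the aldehyde after the coupling. The forward Heck reaction must arylate the terminal carbon of the vinyl group, give the E alkene, tolerate the free phenol and leave the internal acrylate of 6 untouched.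

6 to 4 + 5: the acrylate C=C bond is cut, leading back to a commercial iodophenol aldehyde and a commercial stabilised ylide. The demand is E selectivity and an olefination that proceeds although the phenol can protonate the ylide.

3 to 2 to 1: the vinyl C=C bond (methylenation) and then the O–CH2OCH3 bond are cut, arriving at 1. The protecting group must survive ylide, Heck, carbonylation and hydride conditions and still fall together with the tert-butyl ester at the end.

## Other disconnections considered

Alternative 1: The cut runs through ring A: C3a–C4 and C7–C7a are formed last, and the dihydrofuran oxygen and both stereocentres are taken from the trans lactone A1, (4R,5S)-5-[4-(benzyloxy)-3,5-dimethoxyphenyl]-4-[[tert-butyl(dimethyl)silyl]oxymethyl]oxolan-2-one. In the forward sense its silyl ketene acetal A2 is heated with the bromopyrone A3 (methyl 3-bromo-2-oxo-2H-pyran-5-carboxylate). A cycloaddition of inverse electron demand joins the nucleophilic carbon of A2 to C6 of A3 and the acetal carbon to C3. Extrusion of carbon dioxide and loss of the silanol then aromatise the adduct to A4, methyl (2S,3R)-2-[4-(benzyloxy)-3,5-dimethoxyphenyl]-7-bromo-3-[[tert-butyl(dimethyl)silyl]oxymethyl]-2,3-dihydro-1-benzofuran-5-carboxylate.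
- In favour: the polarity of the two partners fixes the regiochemistry, the step is thermal and metal-free, and neither stereocentre is enolised or broken.
- Better than the chosen plan: the stereochemistry rests on established lactone chemistry and a pericyclic step of a known type, not on an untested enantioselective catalysis.
- Against: A4 is far from the target. The bromine at C7 is only a placeholder for the methoxy group and needs a C–O coupling. The C5 ester is one carbon short and must be reduced, reoxidised and olefinated. A benzyl ether is hard to remove beside a cinnamate alkene and a benzylic C2–O1 bond. A1 itself needs several enantioselective steps.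
- Mechanistic risk: in the aromatisation the ring oxygen O1 is a leaving group in competition with the silyloxy group, and its loss would open the dihydrofuran.
- Step economy: clearly worse, roughly twice the length of the chosen plan.

Alternative 2: The cut is at C3–C3a and at the C9–O bond. The substrate is the iodoaryl allyl ether A7, 5-(dimethoxymethyl)-2-[[(1S)-1-[3,5-dimethoxy-4-(methoxymethoxy)phenyl]prop-2-en-1-yl]oxy]-1-iodo-3-methoxybenzene. It would come from a Mitsunobu etherification of the allylic alcohol A5, (1R)-1-[3,5-dimethoxy-4-(methoxymethoxy)phenyl]prop-2-en-1-ol, with the iodophenol A6, 4-(dimethoxymethyl)-2-iodo-6-methoxyphenol. Bu3SnH and Et3B under air generate the C3a aryl radical, which closes 5-exo-trig onto the vinyl group. Dioxygen traps the C9 radical, and reduction of the hydroperoxide gives the alcohol A8, [(2S,3R)-5-(dimethoxymethyl)-2-[3,5-dimethoxy-4-(methoxymethoxy)phenyl]-7-methoxy-2,3-dihydro-1-benzofuran-3-yl]methanol.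
- Better than the chosen plan: the 5-exo aryl radical closure is a well-precedented ring-forming mode, and C9 arrives directly as the alcohol, so no ester has to be reduced beside the acrylate.
- Equal: two operations follow the key step (acidic unmasking of aldehyde and phenol, then a Knoevenagel–Doebner condensation with malonic acid).
- Against: the C2–O1 bond of A7 is both allylic and benzylic to an electron-rich ring. Making it from A5 with clean inversion is exposed to ionisation, loss of enantiopurity and allylic transposition.
- Against: C3 is set only by substrate control from C2, so the trans preference is plausible but not assured. Dioxygen capture must compete with hydrogen transfer from the tin hydride. The method uses stoichiometric organotin, and A6 is a labile para-hydroxybenzaldehyde acetal.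
- Comparison: the chosen plan sets both centres in one catalyst-controlled event from an achiral precursor, whereas this plan needs a separate asymmetric synthesis of A5 and then a stereochemical relay. Overall it should be about two steps longer.

Alternative 3: The cut is the C3–C3a bond, made by a 1,2-shift of the ring A carbon. The substrate is the flavanone A9, [4-[(2S)-6-bromo-8-methoxy-4-oxo-3,4-dihydro-2H-chromen-2-yl]-2,6-dimethoxyphenyl] 2,2-dimethylpropanoate. In trimethyl orthoformate with H2SO4 it forms an enol ether, which the trivalent iodine reagent PhI(OH)OTs attacks at C3. The ring A carbon then migrates from the former carbonyl carbon to C3 as the iodine leaves. This contracts the pyranone to the dihydrofuran and leaves the old carbonyl carbon as the methyl ester in A10, methyl (2S,3S)-5-bromo-2-[3,5-dimethoxy-4-(2,2-dimethylpropanoyloxy)phenyl]-7-methoxy-2,3-dihydro-1-benzofuran-3-carboxylate.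
- Better than the chosen plan: the ring contraction is a known reaction type on flavanones.
- Equal: the product carries the same C9 methyl ester, so the later reduction is the same. C3 lies α to the ester and can settle in the trans arrangement.
- Against: the electron-rich ring B can migrate in place of the ring A carbon (the isoflavone pathway), which is why its phenol has to be acylated. The strongly acidic medium threatens C2 through ring opening to the chalcone or ionisation of the benzylic ether.
- Against: the bromine is a placeholder that costs a Heck reaction after the key step, the oxidant is stoichiometric, and the enantioenriched A9 needs its own asymmetric step. The pivalate would not survive the basic condensation usually used to assemble such a skeleton.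
- Comparison: stereocontrol is spread over two events (asymmetric flavanone formation, then migration), against one in the chosen plan. The route should be one to two steps longer.

Key step: step 5

Assumptions:
- The ester 8 is (2S,3S) and the alcohols 9 and 10 are (2S,3R). The spatial arrangement is the same; only the substituent priority at C3 changes on reduction.
- The facial preference of a bisoxazoline–palladium complex on a 1,2-diaryl alkene cannot be derived from first principles. Both enantiomers of the ligand are commercially available, and the one leading to (2S,3S)-8 is meant.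

## Route

Step 1
Reactants: 1 syringaldehyde (4-hydroxy-3,5-dimethoxybenzaldehyde)
Product: 2 3,5-dimethoxy-4-(methoxymethoxy)benzaldehyde
Conditions: MOMCl, K2CO3, acetone, 0 °C → rt
Reagents that add atoms: chloromethyl methyl ether, COCCl
Why: O-alkylation of the acidic para-formyl phenol by the α-chloro ether (Williamson type); the aldehyde is untouched and the acetal-type ether is stable to the basic, organometallic and hydride steps that follow.

Step 2
Reactants: 2 3,5-dimethoxy-4-(methoxymethoxy)benzaldehyde
Product: 3 5-ethenyl-1,3-dimethoxy-2-(methoxymethoxy)benzene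
Conditions: Ph3PCH3Br, KOtBu, THF, 0 °C → rt
Reagents that add atoms: methyltriphenylphosphonium bromide, C[P+](c1ccccc1)(c1ccccc1)c1ccccc1.[Br-]
Why: Wittig methylenation with the non-stabilised ylide made in the flask; no stereochemistry arises, and the electron-rich styrene is best kept cold and used soon.

Step 3
Reactants: 4 5-iodovanillin (4-hydroxy-3-iodo-5-methoxybenzaldehyde); 5 tert-butyl (triphenylphosphoranylidene)acetate
Product: 6 tert-butyl (2E)-3-(4-hydroxy-3-iodo-5-methoxyphenyl)prop-2-enoate
Conditions: 5 (2.2 equiv), toluene, 90 °C
Reagents that add atoms: none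
Why: Wittig olefination with a stabilised ylide, which should give the E acrylate; the excess of ylide offsets reversible proton transfer from the phenol, and the aryl iodide is inert.

Step 4
Reactants: 6 tert-butyl (2E)-3-(4-hydroxy-3-iodo-5-methoxyphenyl)prop-2-enoate; 3 5-ethenyl-1,3-dimethoxy-2-(methoxymethoxy)benzene
Product: 7 tert-butyl (2E)-3-[3-[(E)-2-[3,5-dimethoxy-4-(methoxymethoxy)phenyl]ethenyl]-4-hydroxy-5-methoxyphenyl]prop-2-enoate
Conditions: Pd(OAc)2 (5 mol %), P(o-tol)3 (12 mol %), Et3N, DMF, 90 °C
Reagents that add atoms: none
Why: Heck reaction: oxidative addition of the aryl iodide to zerovalent palladium, syn carbopalladation at the unsubstituted vinyl carbon and syn β-hydride elimination should give the E stilbene; the internal, electron-poor acrylate of 6 inserts far more slowly than the terminal styrene, and the free phenol is tolerated with an amine base.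

Step 5
Reactants: 7 tert-butyl (2E)-3-[3-[(E)-2-[3,5-dimethoxy-4-(methoxymethoxy)phenyl]ethenyl]-4-hydroxy-5-methoxyphenyl]prop-2-enoate
Product: 8 methyl (2S,3S)-5-[(1E)-3-tert-butoxy-3-oxoprop-1-en-1-yl]-2-[3,5-dimethoxy-4-(methoxymethoxy)phenyl]-7-methoxy-2,3-dihydro-1-benzofuran-3-carboxylate (2,3-trans)
Conditions: Pd(OCOCF3)2 (10 mol %), Ph-box [2,2'-(propane-2,2-diyl)bis(4-phenyl-4,5-dihydro-1,3-oxazole)] (12 mol %, the enantiomer that delivers 8), 1,4-benzoquinone (1.5 equiv), CO (1–5 bar), MeOH/CH2Cl2 (1:1), −20 → 0 °C
Reagents that add atoms: carbon monoxide, [C-]#[O+]; methanol, CO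
Why: Proposed new method: divalent palladium carrying the bisoxazoline binds the stilbene alkene of 7, the ring A phenol oxygen attacks C2 from the face away from the metal (anti oxypalladation, 5-endo-trig closure of the dihydrofuran ring), the benzylic C3–palladium bond inserts CO with retention, and methanolysis of the acylpalladium species releases 8 and zerovalent palladium, which benzoquinone returns to the divalent state. The closest known reaction types are the palladium-catalysed intramolecular alkoxycarbonylation of hydroxyalkenes under CO, methanol and benzoquinone, and the 5-endo Wacker-type cyclisation of 2-hydroxystilbenes to 2-arylbenzofurans; the proposal intercepts the alkylpalladium intermediate of the latter with CO. C2 is set by the ligand, which must place palladium on the Re face of the alkene (Re at C2 and at C3) so that O1 enters on the Si face of C2 and gives 2S. C3 is not set independently: anti addition across the E alkene followed by retentive insertion puts the ester trans to the C2 aryl group, hence 3S. The step needs CO insertion to outrun β-hydride elimination of the C2 hydrogen, which lies cis to palladium; the bidentate ligand leaves two further sites, taken by the alkene and then by the alkyl group and CO, so CO sits cis to the alkyl group, no site is open for the hydride, and the phenol cannot bind the metal and must attack from outside. Regiochemistry is secured because only C2 is within reach of O1 and the electron-rich ring B stabilises positive charge there. The electron-poor acrylate alkene has no internal nucleophile and should remain a spectator, and the tert-butyl ester and the acetal-type ether are inert to methanol at this temperature.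

Step 6
Reactants: 8 methyl (2S,3S)-5-[(1E)-3-tert-butoxy-3-oxoprop-1-en-1-yl]-2-[3,5-dimethoxy-4-(methoxymethoxy)phenyl]-7-methoxy-2,3-dihydro-1-benzofuran-3-carboxylate
Product: 9 tert-butyl (2E)-3-[(2S,3R)-2-[3,5-dimethoxy-4-(methoxymethoxy)phenyl]-3-(hydroxymethyl)-7-methoxy-2,3-dihydro-1-benzofuran-5-yl]prop-2-enoate
Conditions: LiBH4 (2 equiv), THF, 0 °C → rt; aq. NH4Cl
Reagents that add atoms: none
Why: Chemoselective ester reduction with LiBH4: the non-conjugated methyl ester at C9 is attacked, while the tert-butyl ester is shielded sterically and deactivated by conjugation with the electron-rich ring A; C2 and C3 are not touched, and any enolisation at C3 could only return the more stable trans arrangement.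

Step 7
Reactants: 9 tert-butyl (2E)-3-[(2S,3R)-2-[3,5-dimethoxy-4-(methoxymethoxy)phenyl]-3-(hydroxymethyl)-7-methoxy-2,3-dihydro-1-benzofuran-5-yl]prop-2-enoate
Product: 10 (2E)-3-[(2S,3R)-2-(4-hydroxy-3,5-dimethoxyphenyl)-3-(hydroxymethyl)-7-methoxy-2,3-dihydro-1-benzofuran-5-yl]prop-2-enoic acid
Conditions: TFA/CH2Cl2 (1:4), H2O (5 equiv), 0 °C → rt; aq. NaHCO3, then acidify to pH 3
Reagents that add atoms: none
Why: Acidolysis: the tert-butyl ester fragments to the acid and 2-methylpropene, and the acetal-type aryl ether is hydrolysed to the phenol, formaldehyde and methanol; water traps the cations, the short cold exposure is meant to spare the benzylic C2–O1 bond, and the bicarbonate work-up frees any alcohol esterified by the acid.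

## Compound list

1 | syringaldehyde (4-hydroxy-3,5-dimethoxybenzaldehyde) | COc1cc(C=O)cc(OC)c1O | starting material
2 | 3,5-dimethoxy-4-(methoxymethoxy)benzaldehyde | COCOc1c(OC)cc(C=O)cc1OC | intermediate
3 | 5-ethenyl-1,3-dimethoxy-2-(methoxymethoxy)benzene | COCOc1c(OC)cc(C=C)cc1OC | intermediate
4 | 5-iodovanillin (4-hydroxy-3-iodo-5-methoxybenzaldehyde) | COc1cc(C=O)cc(I)c1O | starting material
5 | tert-butyl (triphenylphosphoranylidene)acetate | CC(C)(C)OC(=O)C=P(c1ccccc1)(c1ccccc1)c1ccccc1 | starting material
6 | tert-butyl (2E)-3-(4-hydroxy-3-iodo-5-methoxyphenyl)prop-2-enoate | COc1cc(/C=C/C(=O)OC(C)(C)C)cc(I)c1O | intermediate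
7 | tert-butyl (2E)-3-[3-[(E)-2-[3,5-dimethoxy-4-(methoxymethoxy)phenyl]ethenyl]-4-hydroxy-5-methoxyphenyl]prop-2-enoate | COc1cc(/C=C/c2cc(/C=C/C(=O)OC(C)(C)C)cc(OC)c2O)cc(OC)c1OCOC | intermediate
8 | methyl (2S,3S)-5-[(1E)-3-tert-butoxy-3-oxoprop-1-en-1-yl]-2-[3,5-dimethoxy-4-(methoxymethoxy)phenyl]-7-methoxy-2,3-dihydro-1-benzofuran-3-carboxylate | COc1cc([C@H]2Oc3c(OC)cc(/C=C/C(=O)OC(C)(C)C)cc3[C@@H]2C(=O)OC)cc(OC)c1OCOC | intermediate
9 | tert-butyl (2E)-3-[(2S,3R)-2-[3,5-dimethoxy-4-(methoxymethoxy)phenyl]-3-(hydroxymethyl)-7-methoxy-2,3-dihydro-1-benzofuran-5-yl]prop-2-enoate | COc1cc([C@H]2Oc3c(OC)cc(/C=C/C(=O)OC(C)(C)C)cc3[C@@H]2CO)cc(OC)c1OCOC | intermediate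
10 | (2E)-3-[(2S,3R)-2-(4-hydroxy-3,5-dimethoxyphenyl)-3-(hydroxymethyl)-7-methoxy-2,3-dihydro-1-benzofuran-5-yl]prop-2-enoic acid | COc1cc([C@H]2Oc3c(OC)cc(/C=C/C(=O)O)cc3[C@@H]2CO)cc(OC)c1O | target

## Step count and least certain steps

Total: 7 steps. Longest linear sequence: 6 steps (steps 1, 2, 4, 5, 6, 7); step 3 is a one-step side branch.

**Step 5 (key step, proposed new method).** The most likely failures are two.
- β-Hydride elimination of the C2 hydrogen may outrun CO insertion. That hydrogen is cis to palladium after anti addition, and elimination aromatises the ring.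
- Facial discrimination on a flat 1,2-diaryl alkene may be insufficient. It is made worse if part of the material reacts through a palladium-bound phenoxide (syn oxypalladation), which delivers O1 to the opposite face of C2 from the same alkene complex.
- A cis ester formed this way could be epimerised at C3 with DBU, but the erosion at C2 could not be repaired.

Fallback by known chemistry (enantioselective intramolecular carbenoid C–H insertion), setting out from 2 and 6 and returning at 8:
- NaBH4 in methanol should reduce 2 to [3,5-dimethoxy-4-(methoxymethoxy)phenyl]methanol F1.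
- Mitsunobu etherification (PPh3, DIAD, THF) of the phenol of 6 with F1 should give tert-butyl (2E)-3-[4-[[3,5-dimethoxy-4-(methoxymethoxy)phenyl]methoxy]-3-iodo-5-methoxyphenyl]prop-2-enoate F2.
- Palladium-catalysed arylation of the zinc enolate BrZnCH2CO2Me (Pd2(dba)3, P(t-Bu)3, THF) should replace iodine by the acetate unit and give tert-butyl (2E)-3-[4-[[3,5-dimethoxy-4-(methoxymethoxy)phenyl]methoxy]-3-methoxy-5-(2-methoxy-2-oxoethyl)phenyl]prop-2-enoate F3.
- Diazo transfer (4-acetamidobenzenesulfonyl azide, DBU, MeCN) should give tert-butyl (2E)-3-[3-(1-diazo-2-methoxy-2-oxoethyl)-4-[[3,5-dimethoxy-4-(methoxymethoxy)phenyl]methoxy]-5-methoxyphenyl]prop-2-enoate F4.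
- The divalent rhodium carboxylate dimer Rh2(R-PTTL)4 (dirhodium tetrakis[N-phthaloyl-(R)-tert-leucinate], or its enantiomer as needed for 2S) in toluene at low temperature should insert the carbenoid into the benzylic C–H bond next to the ether oxygen. This closes the ring as the cis ester methyl (2S,3R)-5-[(1E)-3-tert-butoxy-3-oxoprop-1-en-1-yl]-2-[3,5-dimethoxy-4-(methoxymethoxy)phenyl]-7-methoxy-2,3-dihydro-1-benzofuran-3-carboxylate F5.
- Catalytic NaOMe in methanol should epimerise C3 to the trans ester 8.
- The price is six operations in place of one.

**Step 4 (Heck coupling).** The most likely failure is loss of regiocontrol: arylation at the internal carbon of the electron-rich vinylarene gives a 1,1-diarylethene. Slow oxidative addition of the ortho-phenoxide and thermal polymerisation of 3 add to this. Fallback, setting out from 3 and 6 and returning at 7: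
- Cross-metathesis of 3 with 4,4,5,5-tetramethyl-2-vinyl-1,3,2-dioxaborolane, using second-generation Grubbs catalyst RuCl2(=CHPh)(PCy3)(H2IMes) in CH2Cl2 at 40 °C, should give 2-[(E)-2-[3,5-dimethoxy-4-(methoxymethoxy)phenyl]ethenyl]-4,4,5,5-tetramethyl-1,3,2-dioxaborolane F6.
- Suzuki–Miyaura coupling of F6 with 6 (PdCl2(dppf), K2CO3, dioxane/H2O, 80 °C) forms the bond only at the boron-bearing carbon, with retention of the E geometry, and gives 7.

**Step 6 (LiBH4 reduction).** The most likely failure is loss of chemoselectivity, by 1,4- or 1,2-hydride attack on the conjugated tert-butyl ester. Fallback, setting out from 8 and returning at 9: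
- LiOH in THF/H2O at 0 °C should hydrolyse only the methyl ester and give (2S,3S)-5-[(1E)-3-tert-butoxy-3-oxoprop-1-en-1-yl]-2-[3,5-dimethoxy-4-(methoxymethoxy)phenyl]-7-methoxy-2,3-dihydro-1-benzofuran-3-carboxylic acid F7.
- BH3·SMe2 in THF at 0 °C reduces carboxylic acids in preference to esters and should convert F7 into 9.

**Step 7 (global acidolysis).** The most likely failure is acid-induced ionisation of the C2–O1 bond once the para-phenol is free, leading to ring opening or epimerisation at C2. Capture of tert-butyl or methoxymethyl cations by the electron-rich rings or by the primary alcohol is a second risk. Fallback, setting out from 8 and returning at 10, by reversing the order: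
- The same acid treatment applied to 8 should give (2E)-3-[(2S,3S)-2-(4-hydroxy-3,5-dimethoxyphenyl)-3-(methoxycarbonyl)-7-methoxy-2,3-dihydro-1-benzofuran-5-yl]prop-2-enoic acid F8. At this stage the electron-withdrawing C3 ester disfavours positive charge at C2 and no primary alcohol is present.
- Excess LiBH4 in THF should then reduce only the methyl ester of F8 and give 10, because the acid and the phenol are present as lithium salts that hydride does not attack.

**Step 3 (Wittig on the phenolic aldehyde).** The most likely failure is stalling through proton transfer: the acidic iodophenol protonates the ylide and the resulting phenoxide deactivates the aldehyde. Fallback, setting out from 4 and returning at 6: a Knoevenagel–Doebner condensation of 4 with mono-tert-butyl malonate (pyridine, piperidine, 90 °C), which condenses and decarboxylates to the E tert-butyl acrylate 6 and tolerates free phenols. No new compound is involved.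

## Further compounds

F1 | step 5 | [3,5-dimethoxy-4-(methoxymethoxy)phenyl]methanol | COCOc1c(OC)cc(CO)cc1OC
F2 | step 5 | tert-butyl (2E)-3-[4-[[3,5-dimethoxy-4-(methoxymethoxy)phenyl]methoxy]-3-iodo-5-methoxyphenyl]prop-2-enoate | COc1cc(/C=C/C(=O)OC(C)(C)C)cc(I)c1OCc1cc(OC)c(OCOC)c(OC)c1
F3 | step 5 | tert-butyl (2E)-3-[4-[[3,5-dimethoxy-4-(methoxymethoxy)phenyl]methoxy]-3-methoxy-5-(2-methoxy-2-oxoethyl)phenyl]prop-2-enoate | COc1cc(/C=C/C(=O)OC(C)(C)C)cc(CC(=O)OC)c1OCc1cc(OC)c(OCOC)c(OC)c1
F4 | step 5 | tert-butyl (2E)-3-[3-(1-diazo-2-methoxy-2-oxoethyl)-4-[[3,5-dimethoxy-4-(methoxymethoxy)phenyl]methoxy]-5-methoxyphenyl]prop-2-enoate | COc1cc(/C=C/C(=O)OC(C)(C)C)cc(C(=[N+]=[N-])C(=O)OC)c1OCc1cc(OC)c(OCOC)c(OC)c1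
F5 | step 5 | methyl (2S,3R)-5-[(1E)-3-tert-butoxy-3-oxoprop-1-en-1-yl]-2-[3,5-dimethoxy-4-(methoxymethoxy)phenyl]-7-methoxy-2,3-dihydro-1-benzofuran-3-carboxylate (2,3-cis) | COc1cc([C@H]2Oc3c(OC)cc(/C=C/C(=O)OC(C)(C)C)cc3[C@H]2C(=O)OC)cc(OC)c1OCOC
F6 | step 4 | 2-[(E)-2-[3,5-dimethoxy-4-(methoxymethoxy)phenyl]ethenyl]-4,4,5,5-tetramethyl-1,3,2-dioxaborolane | COCOc1c(OC)cc(/C=C/B2OC(C)(C)C(C)(C)O2)cc1OC
F7 | step 6 | (2S,3S)-5-[(1E)-3-tert-butoxy-3-oxoprop-1-en-1-yl]-2-[3,5-dimethoxy-4-(methoxymethoxy)phenyl]-7-methoxy-2,3-dihydro-1-benzofuran-3-carboxylic acid | COc1cc([C@H]2Oc3c(OC)cc(/C=C/C(=O)OC(C)(C)C)cc3[C@@H]2C(=O)O)cc(OC)c1OCOC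
F8 | step 7 | (2E)-3-[(2S,3S)-2-(4-hydroxy-3,5-dimethoxyphenyl)-3-(methoxycarbonyl)-7-methoxy-2,3-dihydro-1-benzofuran-5-yl]prop-2-enoic acid | COc1cc([C@H]2Oc3c(OC)cc(/C=C/C(=O)O)cc3[C@@H]2C(=O)OC)cc(OC)c1O
F0 | step 3 | none | none
A1 | alternative 1 | (4R,5S)-5-[4-(benzyloxy)-3,5-dimethoxyphenyl]-4-[[tert-butyl(dimethyl)silyl]oxymethyl]oxolan-2-one | COc1cc([C@H]2OC(=O)C[C@@H]2CO[Si](C)(C)C(C)(C)C)cc(OC)c1OCc1ccccc1
A2 | alternative 1 | tert-butyl-[[(2S,3R)-2-[4-(benzyloxy)-3,5-dimethoxyphenyl]-5-(trimethylsilyloxy)-2,3-dihydrofuran-3-yl]methoxy]dimethylsilane | COc1cc([C@H]2OC(O[Si](C)(C)C)=C[C@@H]2CO[Si](C)(C)C(C)(C)C)cc(OC)c1OCc1ccccc1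
A3 | alternative 1 | methyl 3-bromo-2-oxo-2H-pyran-5-carboxylate | COC(=O)C1=COC(=O)C(Br)=C1
A4 | alternative 1 | methyl (2S,3R)-2-[4-(benzyloxy)-3,5-dimethoxyphenyl]-7-bromo-3-[[tert-butyl(dimethyl)silyl]oxymethyl]-2,3-dihydro-1-benzofuran-5-carboxylate | COc1cc([C@H]2Oc3c(Br)cc(C(=O)OC)cc3[C@@H]2CO[Si](C)(C)C(C)(C)C)cc(OC)c1OCc1ccccc1
A5 | alternative 2 | (1R)-1-[3,5-dimethoxy-4-(methoxymethoxy)phenyl]prop-2-en-1-ol | COc1cc([C@@H](C=C)O)cc(OC)c1OCOC
A6 | alternative 2 | 4-(dimethoxymethyl)-2-iodo-6-methoxyphenol | COc1cc(C(OC)OC)cc(I)c1O
A7 | alternative 2 | 5-(dimethoxymethyl)-2-[[(1S)-1-[3,5-dimethoxy-4-(methoxymethoxy)phenyl]prop-2-en-1-yl]oxy]-1-iodo-3-methoxybenzene | COc1cc([C@H](C=C)Oc2c(OC)cc(C(OC)OC)cc2I)cc(OC)c1OCOC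
A8 | alternative 2 | [(2S,3R)-5-(dimethoxymethyl)-2-[3,5-dimethoxy-4-(methoxymethoxy)phenyl]-7-methoxy-2,3-dihydro-1-benzofuran-3-yl]methanol | COc1cc([C@H]2Oc3c(OC)cc(C(OC)OC)cc3[C@@H]2CO)cc(OC)c1OCOC
A9 | alternative 3 | [4-[(2S)-6-bromo-8-methoxy-4-oxo-3,4-dihydro-2H-chromen-2-yl]-2,6-dimethoxyphenyl] 2,2-dimethylpropanoate | COc1cc([C@H]2Oc3c(OC)cc(Br)cc3C(=O)C2)cc(OC)c1OC(=O)C(C)(C)C
A10 | alternative 3 | methyl (2S,3S)-5-bromo-2-[3,5-dimethoxy-4-(2,2-dimethylpropanoyloxy)phenyl]-7-methoxy-2,3-dihydro-1-benzofuran-3-carboxylate | COc1cc([C@H]2Oc3c(OC)cc(Br)cc3[C@@H]2C(=O)OC)cc(OC)c1OC(=O)C(C)(C)C
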